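**Retrosynthetic overview**
- Target ⇒ E,E-bis-chalcone: both saturated chains come from hydrogenation of two enone C=C bonds (last step).
- Bis-chalcone ⇒ diaryl ether dialdehyde + 2 × 2,4-dihydroxyacetophenone: two-directional Claisen–Schmidt condensation makes both C–C bonds in one operation.
- Dialdehyde ⇒ 3,4-dihydroxybenzaldehyde + 4-fluorobenzaldehyde: the key disconnection is the diaryl ether C–O bond, made first by site-selective O-4 arylation of the unprotected catechol (new fluoride-relay SNAr).
- Rings: none is built; all four benzene rings are bought. Ring B (from the fluoroarene) is joined to ring C (catechol ring) through oxygen first, then resorcinol rings A and D are attached together.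

Assumption: the target as drawn has no stereocentre and is achiral, so there is no enantiomer to select; the only stereo-element on the way is the E geometry of the two enones, which the last step removes.

**Step 1**
Reactants: 1 3,4-dihydroxybenzaldehyde (1.05 equiv); 2 4-fluorobenzaldehyde (1.0 equiv)
Product: 5 4-(4-formylphenoxy)-3-hydroxybenzaldehyde, via bis(trimethylsilyl) ether 3 (not isolated), via silylated diaryl ether 4 (not isolated)
Conditions: BSA (1.1 equiv), NMP, rt, 1 h; then 2, CsF (10 mol%), 130 °C, N2, 16 h; then 1 M HCl, THF, rt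
Reagents that add atoms: none
Why: Proposed new method: a fluoride-catalysed silyl-relay SNAr in which BSA first caps both phenols, catalytic fluoride then cleaves the Si–O bond whose phenoxide is the better leaving group (O-4, para to CHO, the same oxygen that reacts in the known 4-O-selective alkylation of the monoanion), this phenoxide adds to the C–F carbon of 2 (addition–elimination through a Meisenheimer complex), and the expelled fluoride removes the next trimethylsilyl group as volatile Me3SiF, so the chain runs without stoichiometric base while O-3 stays silylated, which blocks second arylation, catecholate oxidation and O-to-O Smiles migration of the formylphenyl group; the closest known reaction type is the CsF-catalysed coupling of aryl trimethylsilyl ethers with activated aryl fluorides, which has not been used for site-selective mono-arylation of an unsymmetrical catechol.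

**Step 2**
Reactants: 5 4-(4-formylphenoxy)-3-hydroxybenzaldehyde; 6 1-(2,4-dihydroxyphenyl)ethan-1-one (2.4 equiv)
Product: 7 (2E)-1-(2,4-dihydroxyphenyl)-3-[4-[4-[(1E)-3-(2,4-dihydroxyphenyl)-3-oxoprop-1-en-1-yl]-2-hydroxyphenoxy]phenyl]prop-2-en-1-one
Conditions: KOH (60% aq., 20 equiv), EtOH, 0 °C to rt, Ar, 48 h; then 2 M HCl to pH 3
Reagents that add atoms: none
Why: Two-directional Claisen–Schmidt (crossed aldol) condensation: only 6 can enolise, its enolate adds to each non-enolisable aldehyde of 5, and E1cB loss of water gives the conjugated, thermodynamically preferred E-enones; neither aldehyde is deactivated by a para-phenoxide, and the protic medium at room temperature is too mild for aryl ether migration.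

**Step 3**
Reactants: 7 the E,E-bis-chalcone from step 2
Product: 8 1-(2,4-dihydroxyphenyl)-3-[4-[4-[3-(2,4-dihydroxyphenyl)-3-oxopropyl]-2-hydroxyphenoxy]phenyl]propan-1-one
Conditions: H2 (1 atm), 10% Pd/C (5 mol% Pd), EtOAc–MeOH (4:1), rt, stopped after uptake of 2 equiv H2
Reagents that add atoms: none
Why: Catalytic heterogeneous hydrogenation: the two conjugated C=C bonds take up H2 on Pd much faster than the hydrogen-bonded 2-hydroxyaryl ketones or the diaryl ether react, so stopping at 2 equiv gives the saturated diketone; no stereocentre is formed.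

**Compound list**
1 | 3,4-dihydroxybenzaldehyde (protocatechualdehyde) | O=Cc1ccc(O)c(O)c1 | starting material
2 | 4-fluorobenzaldehyde | O=Cc1ccc(F)cc1 | starting material
3 | 3,4-bis(trimethylsilyloxy)benzaldehyde | C[Si](C)(C)Oc1ccc(C=O)cc1O[Si](C)(C)C | intermediate
4 | 4-(4-formylphenoxy)-3-(trimethylsilyloxy)benzaldehyde | C[Si](C)(C)Oc1cc(C=O)ccc1Oc1ccc(C=O)cc1 | intermediate
5 | 4-(4-formylphenoxy)-3-hydroxybenzaldehyde | O=Cc1ccc(Oc2ccc(C=O)cc2O)cc1 | intermediate
6 | 1-(2,4-dihydroxyphenyl)ethan-1-one (2,4-dihydroxyacetophenone) | CC(=O)c1ccc(O)cc1O | starting material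
7 | (2E)-1-(2,4-dihydroxyphenyl)-3-[4-[4-[(1E)-3-(2,4-dihydroxyphenyl)-3-oxoprop-1-en-1-yl]-2-hydroxyphenoxy]phenyl]prop-2-en-1-one | O=C(/C=C/c1ccc(Oc2ccc(/C=C/C(=O)c3ccc(O)cc3O)cc2O)cc1)c1ccc(O)cc1O | intermediate
8 | 1-(2,4-dihydroxyphenyl)-3-[4-[4-[3-(2,4-dihydroxyphenyl)-3-oxopropyl]-2-hydroxyphenoxy]phenyl]propan-1-one | O=C(CCc1ccc(Oc2ccc(CCC(=O)c3ccc(O)cc3O)cc2O)cc1)c1ccc(O)cc1O | target

**Step count and risk**
Total steps: 3. Longest linear sequence: 3 (from 1 or 2 to 8). The route has three steps, so all three are ranked.

Most likely to fail, in order: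

1. Step 1 (proposed new step). The fluoride chain may be slow for the weakly nucleophilic O-4 phenoxide, and O-to-O silyl migration could erode site selectivity and give the 3-O-aryl isomer. The fallback uses known chemistry, sets out from 2 and comes back at 5, at the cost of one extra step. Commercial vanillin (4-hydroxy-3-methoxybenzaldehyde), in which O-3 is already fixed as a methyl ether, replaces 1. Classical SNAr with 2 (K2CO3, DMF, 120 °C) gives 4-(4-formylphenoxy)-3-methoxybenzaldehyde F1 with unambiguous regiochemistry. Cleavage of the methyl ether with BBr3 (CH2Cl2, −78 to 0 °C), which leaves the diaryl ether and aldehydes intact, then gives 5.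

2. Step 2. Claisen–Schmidt condensations of unprotected polyphenols can stall at the mono-adduct or lose aldehyde to Cannizzaro reaction. The fallback sets out from 5 and comes back at 8, bypassing 7 and replacing the aldol logic by acylation. Knoevenagel–Doebner condensation of 5 with malonic acid (pyridine, cat. piperidine, 90 °C) gives (2E)-3-[4-[4-[(1E)-2-carboxyethenyl]phenoxy]-3-hydroxyphenyl]prop-2-enoic acid F2. Hydrogenation (H2, Pd/C, MeOH) gives 3-[4-[4-(2-carboxyethyl)phenoxy]-3-hydroxyphenyl]propanoic acid F3. Double Friedel–Crafts (Nencki-type) acylation of excess resorcinol in BF3·OEt2 at 85 °C, which acylates para to one hydroxyl and ortho to the other, installs both 2,4-dihydroxyphenyl ketones and gives 8.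

3. Step 3. The free pentaphenol may adsorb strongly on Pd/C or dissolve poorly, and a ketone may over-reduce. The fallback sets out from 7 and comes back at 8 by a protect–reduce–deprotect detour. Ac2O, pyridine and cat. DMAP give the pentaacetate of 7 F4, which is soluble and non-chelating. Homogeneous hydrogenation with RhCl(PPh3)3 (H2 3 atm, THF–t-BuOH), which does not reduce ketones, gives the pentaacetate of 8 F5. K2CO3 in MeOH then removes the acetates to give 8.

**Further compounds**
F1 | step 1 | 4-(4-formylphenoxy)-3-methoxybenzaldehyde | COc1cc(C=O)ccc1Oc1ccc(C=O)cc1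
F2 | step 2 | (2E)-3-[4-[4-[(1E)-2-carboxyethenyl]phenoxy]-3-hydroxyphenyl]prop-2-enoic acid | OC(=O)/C=C/c1ccc(Oc2ccc(/C=C/C(=O)O)cc2O)cc1
F3 | step 2 | 3-[4-[4-(2-carboxyethyl)phenoxy]-3-hydroxyphenyl]propanoic acid | OC(=O)CCc1ccc(Oc2ccc(CCC(=O)O)cc2O)cc1
F4 | step 3 | pentaacetate of 7 (all five phenols acetylated, both alkenes E) | O=C(/C=C/c1ccc(Oc2ccc(/C=C/C(=O)c3ccc(OC(C)=O)cc3OC(C)=O)cc2OC(C)=O)cc1)c1ccc(OC(C)=O)cc1OC(C)=O
F5 | step 3 | pentaacetate of 8 | O=C(CCc1ccc(Oc2ccc(CCC(=O)c3ccc(OC(C)=O)cc3OC(C)=O)cc2OC(C)=O)cc1)c1ccc(OC(C)=O)cc1OC(C)=O
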